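**Remark on the chemistry (assumption):** the SMILES holds no stereocentre and no double-bond geometry, so the target is taken as the single achiral compound 21-(furan-2-yl)henicosa-14,16-diyn-1-ol (C25H38O2). C1–C21 are the chain atoms counted from the CH2OH carbon; O1' and C2'–C5' are the furan atoms.

## Structural features

The target is a linear C21 chain. C1 carries the primary hydroxyl, C1–C13 are thirteen methylene groups, C14≡C15–C16≡C17 is a conjugated diyne, C18–C21 are four methylene groups, and C21 is bonded to C2' of a furan ring whose C3', C4' and C5' are unsubstituted. There is no stereocentre and no alkene geometry, so the problem is one of constitution only. The fragile parts are the 2-alkylfuran and the diyne. The furan is opened by aqueous acid, attacked at C5' by electrophilic halogen and oxidants, and metalated at C5' by alkyllithiums in ethereal solvents. The diyne is sensitive to light and π-acidic transition metals, and polymerises once one end is free. The C1 hydroxyl is robust but must be masked whenever organolithium or bromophosphonium reagents are present. The real difficulty is the unsymmetrical diyne: C13 and C18 are both unactivated methylene carbons, so the halves C14≡C15 and C16≡C17 are electronically indistinguishable, and C15–C16 joins two sp carbons of like polarity. The key step exploits the fact that C16 is an sp carbon bonded only to C15 and C17, while C17 is bonded to the sp3 carbon C18. C17 can therefore start as an acyl carbon, C15 as an acetylide carbon joined to it, and C16 as a one-carbon carbenoid placed on C17, to which C15 then shifts.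

## Logic of the disconnections

**20 back to 19.** The O–Si bond at the C1 oxygen is cut. The hydroxyl has to be masked through two organolithium steps and the PPh3/CBr4 step, and the mask must come off without acid or oxidant. The demand on the forward step is fluoride cleavage that leaves the furan and the diyne alone.

**19 back to 17 (key disconnection, through 18).** The C15–C16 σ bond and the second π bond of C16≡C17 are cut. In the reverse sense the C15 alkynyl group goes from C16 back to C17 and C16 receives two bromine atoms. In one sentence: the diyne is not coupled but rearranged into existence from the cross-conjugated dibromoolefin 17 by a carbenoid 1,2-alkynyl shift. That sentence does not describe a coupling of two alkynes. The gain is that the sp–sp bond between like-polarity carbons is made inside one molecule, so no symmetrical diyne can form, and 17 is one step from a carbonyl compound. The forward step demands bromine–lithium exchange at C16 faster than any deprotonation, and a 1,2-shift faster than C–H insertion or intermolecular trapping.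

**17 back to 16.** The C16=C17 double bond is cut and C16 is traced to CBr4. This turns the carbenoid precursor into a ketone at C17. The forward step is a Wittig-type dibromoolefination of an enolisable ynone that must tolerate the furan and the silyl ether.

**16 back to 13 and 6 (through 14 and 15).** The C15–C17 bond is cut between an acetylide carbon and an acyl carbon. This is the convergent union, and it is polarity-matched, so neither fragment can dimerise. It splits the skeleton into a C15 piece and a C9 piece. The forward step must stop at single addition and must keep the released hydroxylamine from adding to the ynone. The opposite placement of the carbonyl, at C14, would need a C14 ω-oxygenated acyl donor and an alkyne-bearing furan, both less accessible, so that plan would be longer.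

**6 back to 4 (through 5).** The C17–C18 bond is cut: the acyl carbon is delivered as a carbamoyl chloride to the Grignard reagent of the chloride. The forward step must avoid a second addition.

**4 back to 1 and 2 (through 3).** The C21–C2' bond is cut. Furan is the nucleophile at C2' and a four-carbon dihalide the electrophile; the bromide must react in preference to the chloride.

**13 back to 12 and 12 back to 10.** The O–Si bond is cut first. The triple bond is then moved back from C14≡C15 to C2≡C3, a retro-zipper. This places the alkyne next to the hydroxyl, where it can be made by a simple alkylation. The forward isomerisation must run fully to the chain terminus.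

**10 back to 7 and 8 (through 9).** The C3–C4 bond is cut between the acetylide carbon of the propargylic alcohol dianion and a C12 primary bromide. Both are commodity chemicals.

## Other disconnections considered

Alternative 1: The first route that comes to mind cuts C15–C16 between two alkynes. The forward key step is a Cadiot–Chodkiewicz coupling of 15-bromopentadec-14-yn-1-ol A1 with 2-(hex-5-yn-1-yl)furan A2 (cat. CuCl, NH2OH·HCl, aqueous amine). On paper it is about three steps shorter and needs no protecting group, and it is kept as the fallback for the key step. It is not chosen for a mechanistic reason. Both partners are unactivated alkyl alkynes, so copper–halogen exchange between the copper acetylide of A2 and A1 is expected to feed both symmetrical diynes beside the cross product, in the last step and on the most advanced material. The bromination that makes A1 must also be kept away from every furan-containing compound, because electrophilic bromine attacks C5'. The chosen plan makes C15–C16 within one molecule, where no statistical product exists, and joins the fragments by an acyl substitution.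

Alternative 2: Both sp–sp3 bonds, C13–C14 and C17–C18, are cut and a four-carbon linchpin is used. 1,4-Bis(trimethylsilyl)buta-1,3-diyne A3 would be monolithiated and alkylated with 2-(4-iodobutyl)furan A4 to give trimethyl[8-(furan-2-yl)octa-1,3-diyn-1-yl]silane A5. Desilylation would give 2-(octa-5,7-diyn-1-yl)furan A6, which would be lithiated and alkylated with tert-butyl[(13-iodotridecyl)oxy]diphenylsilane A7. The grounds against it are mechanistic and practical. Diynyl lithium reagents are charge-delocalised, weak nucleophiles whose SN2 reactions with unactivated primary halides need strongly coordinating cosolvents and compete with elimination. A6 is a terminal 1,3-diyne of low stability. A7 has an odd-numbered C13 chain that is not a commodity and would need a synthesis about as long as that of 12. Two uncertain alkylations would stand in the linear sequence where the chosen plan has one reliable acyl substitution.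

Alternative 3: The furan is made last and closed at the C3'–C4' carbon–carbon bond. The mixed acrolein acetal tert-butyl({22-[(1-ethoxyprop-2-en-1-yl)oxy]tetracos-23-ene-14,16-diyn-1-yl}oxy)diphenylsilane A8 would undergo ring-closing metathesis with the second-generation Grubbs catalyst. The product, tert-butyl{[21-(5-ethoxy-2,5-dihydrofuran-2-yl)henicosa-14,16-diyn-1-yl]oxy}diphenylsilane A9, would lose ethanol under acid to give the aromatic ring. The ruthenium alkylidene is not orthogonal to the C14–C17 diyne (enyne metathesis), and the aromatisation needs acid in the presence of the acid-labile 2-alkylfuran it creates. The ring that this builds is available as commercial 1, the diyne problem stays unsolved, and the route is longer.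

Key step: step 8

## Route

Step 1
Reactants: 1 furan; 2 1-bromo-4-chlorobutane
Product: 4 2-(4-chlorobutyl)furan, via 2-lithiofuran 3 (not isolated)
Conditions: 1 (1.5 equiv), n-BuLi (1.0 equiv), THF, −78 → 0 °C; then 2, −78 °C → rt
Reagents that add atoms: none
Why: Heteroatom-directed C2 lithiation of furan, then SN2 alkylation of 3 at the C–Br end of 2, which is displaced far faster than the C–Cl end; an excess of cheap, volatile furan keeps 2,5-dialkylation down.

Step 2
Reactants: 4 2-(4-chlorobutyl)furan
Product: 6 5-(furan-2-yl)-N-methoxy-N-methylpentanamide, via Grignard reagent 5 (not isolated)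
Conditions: Mg turnings, cat. I2, THF, reflux; then added to ClC(O)N(OMe)Me (1.3 equiv), THF, −78 → 0 °C; aq NH4Cl
Reagents that add atoms: N-methoxy-N-methylcarbamoyl chloride, CON(C)C(Cl)=O
Why: Grignard formation from the primary chloride, then nucleophilic acyl substitution at the carbamoyl chloride (Weinreb amide synthesis from an organometallic); inverse addition of 5 to an excess of the more electrophilic carbamoyl chloride at low temperature limits a second addition to 6.

Step 3
Reactants: 7 prop-2-yn-1-ol; 8 1-bromododecane
Product: 10 pentadec-2-yn-1-ol, via dilithiated propargyl alcohol 9 (not isolated)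
Conditions: n-BuLi (2.1 equiv), THF/DMPU, −78 → 0 °C; then 8, 0 °C → rt; then H2O
Reagents that add atoms: none
Why: Alkylation of the O,C-dianion of a propargylic alcohol: the acetylide carbon is the more nucleophilic site, so the primary bromide is displaced (SN2) at carbon and the alkoxide is left untouched; DMPU loosens the lithium aggregates.

Step 4
Reactants: 10 pentadec-2-yn-1-ol
Product: 12 pentadec-14-yn-1-ol, via dipotassium alkoxide acetylide 11 (not isolated)
Conditions: KH (4 equiv), H2N(CH2)3NH2, 0 °C → rt; then H2O, 0 °C
Reagents that add atoms: none
Why: Alkyne zipper reaction: potassium 3-aminopropylamide moves the triple bond along the chain by repeated propargyl–allenyl proton shifts, and the equilibria are drained by irreversible formation of the terminal acetylide 11, which water then protonates; the reaction is standard for alk-2-yn-1-ols of this length.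

Step 5
Reactants: 12 pentadec-14-yn-1-ol
Product: 13 tert-butyl(pentadec-14-yn-1-yloxy)diphenylsilane
Conditions: TBDPSCl (1.1 equiv), imidazole (2 equiv), CH2Cl2, rt
Reagents that add atoms: tert-butyl(chloro)diphenylsilane, CC(C)(C)[Si](Cl)(c1ccccc1)c1ccccc1
Why: Imidazole-promoted silylation of a primary alcohol; the TBDPS ether is chosen because it should withstand n-BuLi, the bromophosphonium by-product of step 7 and the cold acid quench of step 6, and it leaves with fluoride under conditions that spare furan and diyne.

Step 6
Reactants: 13 tert-butyl(pentadec-14-yn-1-yloxy)diphenylsilane; 6 5-(furan-2-yl)-N-methoxy-N-methylpentanamide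
Product: 16 20-[(tert-butyldiphenylsilyl)oxy]-1-(furan-2-yl)icos-6-yn-5-one, via lithium acetylide 14 (not isolated), via tetrahedral lithium adduct 15 (not isolated)
Conditions: 13 (1.2 equiv), n-BuLi (1.15 equiv), THF, −78 °C; then 6, −78 → −20 °C; inverse quench into cold 1 M aq HCl
Reagents that add atoms: none
Why: Weinreb ketone synthesis: acetylide 14 adds once to the amide carbonyl (C17) and the five-membered lithium chelate 15 survives until the quench, so no tertiary alcohol can form; the cold acidic inverse quench protonates the released N,O-dimethylhydroxylamine before it can add to the ynone in conjugate fashion. This polarity-matched addition joins the two halves through the C15–C17 bond.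

Step 7
Reactants: 16 20-[(tert-butyldiphenylsilyl)oxy]-1-(furan-2-yl)icos-6-yn-5-one
Product: 17 tert-butyl{[16-(dibromomethylidene)-20-(furan-2-yl)icos-14-yn-1-yl]oxy}diphenylsilane
Conditions: CBr4 (2 equiv), PPh3 (4 equiv), CH2Cl2, 0 °C (ylide preformed); then 16, 0 °C → rt
Reagents that add atoms: carbon tetrabromide, BrC(Br)(Br)Br
Why: Ramirez–Corey–Fuchs dibromoolefination: Ph3P=CBr2, formed from CBr4 and PPh3, undergoes a Wittig reaction with the ynone carbonyl, which is more electrophilic than a dialkyl ketone; CBr4 supplies the future C16. Adding 16 to the preformed ylide keeps free PPh3 low and so disfavours phosphine conjugate addition to the ynone.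

Step 8
Reactants: 17 tert-butyl{[16-(dibromomethylidene)-20-(furan-2-yl)icos-14-yn-1-yl]oxy}diphenylsilane
Product: 19 tert-butyl{[21-(furan-2-yl)henicosa-14,16-diyn-1-yl]oxy}diphenylsilane, via bromolithio carbenoid 18 (not isolated)
Conditions: n-BuLi (1.15 equiv), hexanes, −78 °C, then warm to −20 °C; aq NH4Cl
Reagents that add atoms: none
Why: Fritsch–Buttenberg–Wiechell rearrangement of an alkylidene carbenoid. Bromine–lithium exchange at the CBr2 carbon (target C16) of 17 is far faster at −78 °C in hexanes than deprotonation of furan C5'–H or of the propargylic and allylic CH2 groups, and gives the 1-bromo-1-lithioalkene 18. On warming, 18 loses LiBr while a substituent of C17 shifts with its bonding pair to C16; the alkynyl group (C15) has the higher migratory aptitude, so the C15–C16 bond and the C16≡C17 triple bond form in the same event. The constitution of 19 does not depend on which substituent migrates or on the E/Z geometry of 18, since a shift of the C18 alkyl chain would give the same diyne. The closest known reaction type is the carbenoid rearrangement of ynone-derived 1,1-dibromoolefins to unsymmetrical 1,3-diynes and triynes, which accepts alkyl substituents at the olefin. No ring is closed and no stereocentre is formed. The selectivity needed is 1,2-shift over 1,5 C–H insertion into C20–H and over intermolecular trapping; the non-coordinating solvent keeps the species a tight lithium carbenoid instead of a free carbene, and the sp carbon bridges readily. Because both alkyne halves already sit in one molecule, no homocoupled diyne can arise.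

Step 9
Reactants: 19 tert-butyl{[21-(furan-2-yl)henicosa-14,16-diyn-1-yl]oxy}diphenylsilane
Product: 20 21-(furan-2-yl)henicosa-14,16-diyn-1-ol
Conditions: TBAF (1.2 equiv), THF, 0 °C → rt; then H2O; work-up in dim light under argon
Reagents that add atoms: none
Why: Fluoride-induced Si–O cleavage driven by the strong Si–F bond; the non-acidic medium leaves the 2-alkylfuran and the diyne untouched.

## Compound list

1 | furan | c1ccoc1 | starting material
2 | 1-bromo-4-chlorobutane | ClCCCCBr | starting material
3 | 2-lithiofuran | [Li]c1ccco1 | intermediate (not isolated)
4 | 2-(4-chlorobutyl)furan | ClCCCCc1ccco1 | intermediate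
5 | [4-(furan-2-yl)butyl]magnesium chloride | Cl[Mg]CCCCc1ccco1 | intermediate (not isolated)
6 | 5-(furan-2-yl)-N-methoxy-N-methylpentanamide | CON(C)C(=O)CCCCc1ccco1 | intermediate
7 | prop-2-yn-1-ol | OCC#C | starting material
8 | 1-bromododecane | BrCCCCCCCCCCCC | starting material
9 | lithium 3-lithioprop-2-yn-1-olate | [Li]OCC#C[Li] | intermediate (not isolated)
10 | pentadec-2-yn-1-ol | OCC#CCCCCCCCCCCCC | intermediate
11 | potassium 15-potassiopentadec-14-yn-1-olate | [K]OCCCCCCCCCCCCCC#C[K] | intermediate (not isolated)
12 | pentadec-14-yn-1-ol | OCCCCCCCCCCCCCC#C | intermediate
13 | tert-butyl(pentadec-14-yn-1-yloxy)diphenylsilane | CC(C)(C)[Si](OCCCCCCCCCCCCCC#C)(c1ccccc1)c1ccccc1 | intermediate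
14 | lithium acetylide of 13, {15-[(tert-butyldiphenylsilyl)oxy]pentadec-1-yn-1-yl}lithium | CC(C)(C)[Si](OCCCCCCCCCCCCCC#C[Li])(c1ccccc1)c1ccccc1 | intermediate (not isolated)
15 | lithium alkoxide of the hemiaminal from 14 and 6 (racemic; carbinol carbon bears OLi, N(OMe)Me, the 4-(furan-2-yl)butyl group and the alkynyl group) | CC(C)(C)[Si](OCCCCCCCCCCCCCC#CC(O[Li])(N(C)OC)CCCCc1ccco1)(c1ccccc1)c1ccccc1 | intermediate (not isolated)
16 | 20-[(tert-butyldiphenylsilyl)oxy]-1-(furan-2-yl)icos-6-yn-5-one | CC(C)(C)[Si](OCCCCCCCCCCCCCC#CC(=O)CCCCc1ccco1)(c1ccccc1)c1ccccc1 | intermediate
17 | tert-butyl{[16-(dibromomethylidene)-20-(furan-2-yl)icos-14-yn-1-yl]oxy}diphenylsilane (the CBr2 carbon is target C16) | CC(C)(C)[Si](OCCCCCCCCCCCCCC#CC(=C(Br)Br)CCCCc1ccco1)(c1ccccc1)c1ccccc1 | intermediate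
18 | 1-bromo-1-lithioalkene carbenoid from 17 (one Br of the CBr2 group replaced by Li; E/Z not defined) | CC(C)(C)[Si](OCCCCCCCCCCCCCC#CC(=C(Br)[Li])CCCCc1ccco1)(c1ccccc1)c1ccccc1 | intermediate (not isolated)
19 | tert-butyl{[21-(furan-2-yl)henicosa-14,16-diyn-1-yl]oxy}diphenylsilane | CC(C)(C)[Si](OCCCCCCCCCCCCCC#CC#CCCCCc1ccco1)(c1ccccc1)c1ccccc1 | intermediate
20 | 21-(furan-2-yl)henicosa-14,16-diyn-1-ol | OCCCCCCCCCCCCCC#CC#CCCCCc1ccco1 | target

## Step count and least certain steps

Total step count: 9. Longest linear sequence: 7 steps (steps 3 to 9, from 7 and 8). The furan branch (steps 1 and 2) joins at step 6.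

**Step 8 (key step).** The most likely failures are premature protonation of carbenoid 18 to a monobromoolefin, capture of 18 by n-BuLi, competing 1,5 C–H insertion, and metalation of the furan at C5' if the exchange is slowed by poor solubility in hexanes. The fallback gives up the rearrangement and forms C15–C16 by copper coupling; it sets out from 13 and from 4 and comes back at 19. Compound 13 is brominated at the alkyne terminus (NBS, cat. AgNO3, acetone) to give [(15-bromopentadec-14-yn-1-yl)oxy](tert-butyl)diphenylsilane F1, so the electrophilic bromine never meets a furan. Compound 4 is treated with lithium acetylide–ethylenediamine complex in DMSO to give 2-(hex-5-yn-1-yl)furan F2. Cadiot–Chodkiewicz coupling of F1 with F2 (cat. CuCl, NH2OH·HCl, n-BuNH2, H2O/Et2O, 0 °C) should give 19, at the cost of some symmetrical diyne.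

**Step 7.** The Wittig-type olefination of an enolisable ketone may be slow or incomplete, free PPh3 may add to the ynone in conjugate fashion, and the bromophosphonium by-product may erode the silyl ether. The fallback keeps C16 as a carbon from CBr4 and C17 as an acyl carbon but moves the olefination to an aldehyde and replaces the carbenoid shift by a palladium-catalysed coupling; it sets out from 6 and comes back at 19. Reduction of 6 (DIBAL-H, THF, −78 °C) gives 5-(furan-2-yl)pentanal F3. Dibromoolefination (CBr4, PPh3, CH2Cl2, 0 °C), fast for an aldehyde, gives 2-(6,6-dibromohex-5-en-1-yl)furan F4. Coupling of F4 with 13 under a zerovalent palladium catalyst (Pd2(dba)3, tris(2-furyl)phosphine, iPr2NEt, DMF, 80 °C) with loss of two HBr should give 19.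

**Step 6.** The released N,O-dimethylhydroxylamine may add to the ynone during warming or quench, and the chelate may collapse early and allow double addition. The fallback forms the C17–C18 bond instead of C15–C17 and releases no amine nucleophile at the ynone stage; it sets out from 13 and from 4 and comes back at 16. Lithiation of 13 and formylation with DMF (inverse quench into aq KH2PO4) give 16-[(tert-butyldiphenylsilyl)oxy]hexadec-2-ynal F5. Addition of Grignard reagent 5, made from 4 as in step 2, at −78 °C gives racemic 20-[(tert-butyldiphenylsilyl)oxy]-1-(furan-2-yl)icos-6-yn-5-ol F6. Oxidation with MnO2 in CH2Cl2 gives 16.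

**Step 2.** Grignard reagent 5 may add a second time to 6 and give the symmetrical ketone, and Wurtz homocoupling may occur while the Grignard reagent forms from the chloride. The fallback separates carbon–carbon bond formation from amide formation; it sets out from 4 and comes back at 6. Reagent 5 is quenched with CO2 to give 5-(furan-2-yl)pentanoic acid F7, which is activated with 1,1'-carbonyldiimidazole and treated with MeNH(OMe)·HCl to give 6.

## Further compounds

F1 | step 8 | [(15-bromopentadec-14-yn-1-yl)oxy](tert-butyl)diphenylsilane | CC(C)(C)[Si](OCCCCCCCCCCCCCC#CBr)(c1ccccc1)c1ccccc1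
F2 | step 8 | 2-(hex-5-yn-1-yl)furan | C#CCCCCc1ccco1
F3 | step 7 | 5-(furan-2-yl)pentanal | O=CCCCCc1ccco1
F4 | step 7 | 2-(6,6-dibromohex-5-en-1-yl)furan | BrC(Br)=CCCCCc1ccco1
F5 | step 6 | 16-[(tert-butyldiphenylsilyl)oxy]hexadec-2-ynal | CC(C)(C)[Si](OCCCCCCCCCCCCCC#CC=O)(c1ccccc1)c1ccccc1
F6 | step 6 | 20-[(tert-butyldiphenylsilyl)oxy]-1-(furan-2-yl)icos-6-yn-5-ol (racemic) | CC(C)(C)[Si](OCCCCCCCCCCCCCC#CC(O)CCCCc1ccco1)(c1ccccc1)c1ccccc1
F7 | step 2 | 5-(furan-2-yl)pentanoic acid | OC(=O)CCCCc1ccco1
A1 | alternative 1 | 15-bromopentadec-14-yn-1-ol | OCCCCCCCCCCCCCC#CBr
A2 | alternative 1 | 2-(hex-5-yn-1-yl)furan | C#CCCCCc1ccco1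
A3 | alternative 2 | 1,4-bis(trimethylsilyl)buta-1,3-diyne | C[Si](C)(C)C#CC#C[Si](C)(C)C
A4 | alternative 2 | 2-(4-iodobutyl)furan | ICCCCc1ccco1
A5 | alternative 2 | trimethyl[8-(furan-2-yl)octa-1,3-diyn-1-yl]silane | C[Si](C)(C)C#CC#CCCCCc1ccco1
A6 | alternative 2 | 2-(octa-5,7-diyn-1-yl)furan | C#CC#CCCCCc1ccco1
A7 | alternative 2 | tert-butyl[(13-iodotridecyl)oxy]diphenylsilane | CC(C)(C)[Si](OCCCCCCCCCCCCCI)(c1ccccc1)c1ccccc1
A8 | alternative 3 | tert-butyl({22-[(1-ethoxyprop-2-en-1-yl)oxy]tetracos-23-ene-14,16-diyn-1-yl}oxy)diphenylsilane (mixture of diastereomers) | CC(C)(C)[Si](OCCCCCCCCCCCCCC#CC#CCCCCC(OC(OCC)C=C)C=C)(c1ccccc1)c1ccccc1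
A9 | alternative 3 | tert-butyl{[21-(5-ethoxy-2,5-dihydrofuran-2-yl)henicosa-14,16-diyn-1-yl]oxy}diphenylsilane (mixture of diastereomers) | CC(C)(C)[Si](OCCCCCCCCCCCCCC#CC#CCCCCC1C=CC(OCC)O1)(c1ccccc1)c1ccccc1
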